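# Total synthesis plan for CNP0146024.1 (compound 40)

## The problem

Briarane numbering is used throughout: C1 is the quaternary ring-fusion carbon with methyl C15, C2 and C9 are the acetoxy carbons, C5=C6 is the trisubstituted alkene, C7–C8–C17–C19 are the lactone carbons, C10 is the ring-fusion CH and C11–C14 complete the six-membered ring. Compound 40 is a cyclohexene (ring A) trans-fused through C1–C10 to a ten-membered carbocycle (ring B), which is trans-fused through C7–C8 to a γ-lactone (ring C). It has nine stereocentres (C1, C2, C7, C8, C9, C10, C11, C12, C17), three of them fully substituted (C1, C8, C11), and a (Z)-alkene inside the medium ring.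

The trans pair C1/C10 decides the faces of ring A, so it can control the cis-diol at C11/C12. C10 can guide C9, the C9 hydroxyl can guide C7 by 1,3-induction, and a tether from O7 can deliver C17 to C8. C2 is neopentyl, next to quaternary C1, has only a weak substrate bias and is better set by a reagent.

The β-hydroxy-γ-lactone will not survive rough treatment (retro-aldol, dehydration to the butenolide, epimerization at C17). The allylic C7–O and C12–O bonds are sensitive too. The two acetates must be placed on C2 and C9 only, beside three hydroxyls that stay free. The ten-membered ring needs a closure that tolerates this density of functional groups.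

The feature that opens the structure is ring A itself. It is a cyclohexene whose neighbouring carbons C1 (quaternary, methyl plus C2) and C10 (C9) carry trans carbon branches, with oxygen at C12 para to C1. This is the retron of a [4+2] cycloaddition that forms C1–C14 and C10–C11 from a 2-silyloxy diene and a formyl-activated (E)-2-methylbutenedioic half-ester.

## Retrosynthesis

**End game (40 ← 39 ← 38 ← 37).** The C11/C12 cis-diol is kept as an acetonide until the last step. Desilylation of 37 then exposes only the secondary C2 and C9 hydroxyls (38) beside the unreactive tertiary C8 hydroxyl, they are acetylated (39), and mild acid releases 40. Introducing the acetates earlier is ruled out by the hydride, enolate and samarium steps. This cut is only protecting-group logic, and it asks that the β-hydroxy lactone meets neither strong base nor strong acid.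

**Ring C, cut C8–C17 (37 ← 35).** Opening the lactone C–O bond would leave the quaternary carbinol C8 unsolved. Cutting C8–C17 instead traces both C8 and C17 to an intramolecular samarium Reformatsky reaction. The samarium enolate 36 of the α-bromopropanoate on O7 adds to a C8 ketone in 35. The tether delivers C17, and the ring torsion and the size of the C9 branch decide the rest. The precursor 35 has no ring C and two stereocentres fewer. It comes from the 7,9-diol 31 by selective acylation of the allylic C7 hydroxyl (33), silylation of C9 (34) and release of the ketone from a dithiane.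

**C7, functional-group change (31 ← 29 ← 28).** The configuration at C7 is not left to the ring closure. The allylic alcohol 28 is oxidized to the ring enone 29 and reduced from the boron chelate 30 of the free C9 hydroxyl, which gives the 7,9-syn diol 31 that the target requires. This costs two steps and buys a predictable stereocentre.

**Ring B, cut C6–C7 (28 ← 26).** The alternatives for closing ring B are weaker:
- Metathesis at C5=C6 must form a trisubstituted alkene in a medium ring.
- Carbanion alkylation at C7–C8 puts a carbanion β to the C9 oxygen, which invites elimination.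
- Closure at C2–C3 has no reliable nucleophile.

The Nozaki–Hiyama–Kishi reaction of a (Z)-alkenyl iodide (C6) with an aldehyde (C7) runs under neutral conditions, tolerates the free hydroxyl and the thioacetal, and transfers the alkene geometry into the ring (via alkenylchromium 27). The precursor 26 is acyclic in ring B. The forward reaction only has to close a ten-membered ring at high dilution.

**C8–C9 (26 ← 25 ← 22 + 23).** The two-carbon unit C7–C8 is ethyl 1,3-dithiane-2-carboxylate 23. Its lithium enolate 24 adds to the C9 aldehyde 22 and brings C8 as a masked ketone and C7 as an ester that is reduced to the aldehyde. A dithiane anion with an oxygen on the neighbouring carbon is never needed. The forward reaction must choose the right face of the aldehyde at C9; chelation to the C11 oxygen and the bulk of C1 point the same way.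

**C3–C4 and C2 (22 ← 21 ← 20 ← 19 ← 18 ← 12 + 16).** Direct addition of a C3 organometallic carrying the iodoalkene to the C2 aldehyde is not compatible with the iodide and would leave C2 to substrate control. Instead the aldehyde is turned into a methyl ketone, whose only enolizable position is C3. Its lithium enolate 17 is alkylated with the (Z)-iodoallyl bromide 16 (C4–C6 and the C5 methyl). The bromide is made in two steps from prop-2-yn-1-ol 13 through the alkenylmagnesium 14 and alcohol 15. The resulting ketone 18 is reduced under oxazaborolidine control to the (2R)-carbinol 19. Silylation (20), ester reduction (21) and oxidation give 22.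

**Ring A oxygenation (12 ← 11 ← 10 ← 9 ← 8 ← 7 ← 5 ← 4).** Enolate hydroxylation at C11 followed by ketone reduction at C12 was considered. Conformational analysis of the α-hydroxy enone suggests that hydride would enter anti to the axial C11 methyl and give the trans-diol. The silyl enol ether of 4 is therefore taken to the enone 5, the cross-conjugated dienolate 6 is trapped as the dienyl triflate 7, and reduction gives the diene 8. Osmium-catalysed syn-dihydroxylation of the derived methyl ketone 10 (from 8 via carbinol 9) then delivers the cis-diol 11 in one stereospecific step. It occurs on the face opposite the C10 branch. The acetonide 12 follows. The C11 centre of the cycloadduct is discarded on the way.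

**Ring A, cut C1–C14 and C10–C11 (4 ← 2 + 3; 2 ← 1).** The key disconnection gives the (Z)-silyloxy diene 2 (one step from pent-1-en-3-one 1) and the commercial aldehyde ester 3. It removes the ring, the quaternary centre and the trans relationship of C2 and C9 at once. The forward cycloaddition must be regioselective, trans-specific and enantioselective; the formyl group, the E geometry and a chiral oxazaborolidinium catalyst provide these.

## Roads not taken

**Alternative 1: ring-contracting [2,3]-Wittig rearrangement.** The cut is C7–C8, after ring B has been widened by an O–CH2 bridge. In the thirteen-membered C7-stannyl allylic ether A1, tin–lithium exchange with an alkyllithium would give the α-alkoxy carbanion at C7. This rearranges onto C8 and contracts the ring to the carbinol A2, with the C7 hydroxyl and an isopropenyl group on C8.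
- Merits: the macrocycle is closed as an easier thirteen-membered ether, C7 and C8 are set together, and no high-dilution C–C closure is needed. In this respect it is better than the chosen plan.
- Weak points: C8 arrives as a C–H carbon with an isopropenyl group. The tertiary hydroxyl at C8, the carboxyl oxidation level at C19 and the C17 stereocentre must all be added afterwards on a crowded ring. The α-alkoxy organolithium must form next to several silyl ethers, and a [1,2]-shift competes. The transannular sense of the rearrangement is hard to predict. The strategy also says nothing about the origin of ring A.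
- Comparison: the chosen plan sets against it a lactone annulation that creates C8 and C17 at their final oxidation levels, and a catalytic source of absolute configuration at the start.

**Alternative 2: chiral-pool ring A, conjugate addition then aldol.** The cuts are C9–C10 and C1–C2 on a preformed cyclohexenone. Copper-catalysed addition of a silylmethyl Grignard reagent (a masked hydroxymethyl group) to enone A3 is followed by transmetalation of the enolate to zinc and capture by aldehyde A4. This would give ketone A5 with the quaternary C1, the C2 carbinol and the whole C2–C7 chain.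
- Merits: absolute configuration is bought, not made. The three-component union is convergent and brings the (Z)-alkene in from a terpene alcohol. For C1, C2 and C10 it is at least as short as the chosen plan.
- Weak points: the aldol of a fully substituted zinc enolate with an enolizable aldehyde is reversible and gives little control at C2. Ring A arrives with oxygen at C12 and C14 but without the C11 methyl, the C11 hydroxyl or the C13=C14 alkene, so a carbonyl transposition and a separate build-up of the C11 carbinol are needed. C9 arrives as CH2–Si and must be oxidized and extended.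
- Comparison: the chosen cycloaddition places the C12 oxygen and the C11 methyl directly. It pays with a longer sequence on the C2 side.

**Alternative 3: biomimetic transannular cyclization.** The cut is C1–C10 across a fourteen-membered ring. A dialkylaluminium chloride would activate the C13 enone of macrocycle A6, C10 of the C10=C11 alkene attacks C1, and the C12 carbonate traps the C11 cation, giving A7. This closes rings A and B and sets C1, C10 and C11 in one step with the butenolide in place.
- Merits: if it works it is clearly the shortest road. The chosen plan cannot match its step economy.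
- Weak points: the macrocycle A6 needs its own long synthesis with two defined trisubstituted alkenes. The facial course of the transannular attack is unproven, and ene and Prins pathways compete. The product still needs net hydration of the tetrasubstituted butenolide alkene (hydroxyl at C8, hydrogen at C17), for which there is no mild method, and conversion of the C13 ketone into the C13=C14 alkene.
- Comparison: the chosen plan sets against it stereocentres formed one at a time by reactions with understood control elements.

Key step: step 2

Assumption: the sense of induction of the oxazaborolidinium catalyst is taken from the usual pre-transition-state model for α-substituted enals. The (R)-proline-derived catalyst is written, and its (S) antipode would be used unchanged if the opposite sense were found.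

## Route

Step 1
Reactants: 1 pent-1-en-3-one
Product: 2 (Z)-3-(triethylsilyloxy)penta-1,3-diene
Conditions: Et3SiOTf, Et3N, Et2O, 0 °C
Reagents that add atoms: triethylsilyl trifluoromethanesulfonate, CC[Si](CC)(CC)OS(=O)(=O)C(F)(F)F
Why: Amine-mediated enol silylation of an ethyl ketone (silyl enol ether formation) gives the (Z)-enol ether, in which the methyl group points away from the vinyl group, as the s-cis diene needs.

Step 2
Reactants: 2 (Z)-3-(triethylsilyloxy)penta-1,3-diene; 3 ethyl (E)-3-methyl-4-oxobut-2-enoate
Product: 4 ring A silyl enol ether ethyl 6-formyl-2,6-dimethyl-3-(triethylsilyloxy)cyclohex-3-ene-1-carboxylate (C2 formyl on C1 trans to the C9 ester on C10)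
Conditions: (R)-3,3-diphenyl-1-(o-tolyl)tetrahydro-1H,3H-pyrrolo[1,2-c][1,3,2]oxazaborole (20 mol %), Tf2NH (18 mol %), CH2Cl2, −78 °C
Reagents that add atoms: none
Why: The N-protonated oxazaborolidine binds the formyl oxygen of 3, lowers the LUMO and leaves one face of the C1=C10 bond open; the diene terminus C11, made nucleophilic by the 2-silyloxy group, bonds to C10 (β to the bound aldehyde) slightly ahead of C14–C1 in a concerted, asynchronous [4+2] cycloaddition. The closest known reaction type is the oxazaborolidinium-catalysed enantioselective Diels–Alder reaction of α-substituted enals with 2-silyloxy-1,3-dienes. Ring A is closed in the cycloaddition itself, suprafacially on both partners, as a six-membered ring. C1 and C10 are set relative to each other by the E geometry of the dienophile (formyl and ester trans, hence the later trans ring fusion) and absolutely by the catalyst-shielded face; C11 follows from the endo position of the bound formyl group and the outward methyl of the (Z)-enol ether and is provisional. The step needs para regioselectivity (silyloxy at C12 against formyl on C1), which the matched polarization of the two partners secures, and cycloaddition in preference to Mukaiyama–Michael addition, which the low temperature and the non-nucleophilic triflimide counter-ion favour.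

Step 3
Reactants: 4 ring A silyl enol ether
Product: 5 ring A enone ethyl 2-formyl-2,6-dimethyl-5-oxocyclohex-3-ene-1-carboxylate
Conditions: Pd(OAc)2 (1.1 equiv), MeCN, 25 °C
Reagents that add atoms: none
Why: Saegusa–Ito oxidation: palladation of the enol ether at C13 and β-hydride elimination from C14 give the C12 enone regiospecifically, because the quaternary C1 allows no other elimination.

Step 4
Reactants: 5 ring A enone
Product: 7 ring A dienyl triflate ethyl 2-formyl-2,6-dimethyl-5-(trifluoromethylsulfonyloxy)cyclohexa-3,5-diene-1-carboxylate, via potassium dienolate 6 (not isolated)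
Conditions: KN(SiMe3)2, THF, −78 °C; then PhNTf2, −78 → 0 °C
Reagents that add atoms: N-phenylbis(trifluoromethanesulfonimide), O=S(=O)(N(c1ccccc1)S(=O)(=O)C(F)(F)F)C(F)(F)F
Why: Enol triflate formation: the enone has a single enolizable position (C11, since C1 is quaternary), so the cross-conjugated dienolate forms regiospecifically and is O-sulfonylated; the provisional C11 stereocentre is erased here.

Step 5
Reactants: 7 ring A dienyl triflate
Product: 8 ring A diene aldehyde ethyl 2-formyl-2,6-dimethylcyclohexa-3,5-diene-1-carboxylate
Conditions: Pd(OAc)2 (5 mol %), PPh3, HCO2H, n-Bu3N, DMF, 60 °C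
Reagents that add atoms: none
Why: Palladium-catalysed formate reduction of an alkenyl triflate (oxidative addition, formate exchange, decarboxylation, reductive elimination) gives the 1,3-diene and leaves the aldehyde and the ester alone.

Step 6
Reactants: 8 ring A diene aldehyde
Product: 9 ring A diene carbinol ethyl 2-(1-hydroxyethyl)-2,6-dimethylcyclohexa-3,5-diene-1-carboxylate (both C2 epimers)
Conditions: MeMgBr, THF, −78 °C; AcOH quench at −78 °C
Reagents that add atoms: methylmagnesium bromide, C[Mg]Br
Why: Grignard addition to the non-enolizable aldehyde brings in C3; at −78 °C the ester is not attacked, and the configuration of the carbinol does not matter because it is oxidized next.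

Step 7
Reactants: 9 ring A diene carbinol
Product: 10 ring A diene methyl ketone ethyl 2-acetyl-2,6-dimethylcyclohexa-3,5-diene-1-carboxylate
Conditions: Dess–Martin periodinane, NaHCO3, CH2Cl2, 0 °C → rt
Reagents that add atoms: none
Why: Dess–Martin oxidation of a secondary alcohol under buffered conditions gives the methyl ketone, which can be enolized only towards C3.

Step 8
Reactants: 10 ring A diene methyl ketone
Product: 11 ring A cis-diol ethyl 2-acetyl-5,6-dihydroxy-2,6-dimethylcyclohex-3-ene-1-carboxylate (C11 and C12 hydroxyls cis, both trans to the ester)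
Conditions: OsO4 (3 mol %), N-methylmorpholine N-oxide, acetone/H2O, 0 °C → rt
Reagents that add atoms: osmium tetroxide, O=[Os](=O)(=O)=O; N-methylmorpholine N-oxide, C[N+]1([O-])CCOCC1; water, O
Why: Upjohn dihydroxylation: OsO4 adds suprafacially to the more electron-rich trisubstituted C11=C12 bond from the face opposite the allylic C10 ester branch and the C1 methyl, so both hydroxyls are cis to each other and syn to H-10, as in the target. The C13=C14 bond next to the quaternary C1 reacts more slowly.

Step 9
Reactants: 11 ring A cis-diol
Product: 12 ring A acetonide methyl ketone (11,12-O-isopropylidene derivative of 11)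
Conditions: Me2C(OMe)2, pyridinium p-toluenesulfonate (cat.), CH2Cl2, rt
Reagents that add atoms: 2,2-dimethoxypropane, COC(C)(C)OC
Why: Acetal exchange on a cis-1,2-diol; the acetonide keeps the C11 and C12 hydroxyls out of every later step, including the final acetylation.

Step 10
Reactants: 13 prop-2-yn-1-ol
Product: 15 (Z)-3-iodo-2-methylprop-2-en-1-ol, via alkenylmagnesium alkoxide 14 (not isolated)
Conditions: MeMgBr (2.5 equiv), CuI (10 mol %), THF, −10 °C → rt; then I2, −78 → 0 °C
Reagents that add atoms: methylmagnesium bromide, C[Mg]Br; iodine, II
Why: Copper-catalysed carbomagnesiation of a propargylic alkoxide: methyl goes to the internal carbon anti to magnesium, which is held by the alkoxide, and iodinolysis with retention gives the (Z)-iodoalkene that carries C4, C5, C6 and the C5 methyl.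

Step 11
Reactants: 15 (Z)-3-iodo-2-methylprop-2-en-1-ol
Product: 16 (Z)-3-bromo-1-iodo-2-methylprop-1-ene
Conditions: CBr4, PPh3, CH2Cl2, 0 °C
Reagents that add atoms: carbon tetrabromide, BrC(Br)(Br)Br
Why: Appel bromination of a primary allylic alcohol; SN2 displacement of the oxyphosphonium group leaves the alkene geometry untouched.

Step 12
Reactants: 12 ring A acetonide methyl ketone; 16 (Z)-3-bromo-1-iodo-2-methylprop-1-ene
Product: 18 C2 ketone bearing the (Z)-5-iodo-4-methylpent-4-enoyl chain on C1, via lithium enolate 17 (not isolated)
Conditions: LiN(i-Pr)2, THF, −78 °C; then 16, DMPU, −78 → −40 °C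
Reagents that add atoms: none
Why: Kinetic lithium enolate alkylation: the acetyl group on quaternary C1 can be deprotonated only at C3, and the allylic bromide reacts by SN2 at C4 to form C3–C4. The low temperature keeps the enolate from attacking the neighbouring ester.

Step 13
Reactants: 18 C2 ketone
Product: 19 (2R)-carbinol
Conditions: (S)-1-methyl-3,3-diphenyltetrahydro-1H,3H-pyrrolo[1,2-c][1,3,2]oxazaborole (0.3 equiv), BH3·SMe2, THF, −20 °C
Reagents that add atoms: none
Why: Corey–Bakshi–Shibata reduction: the ketone binds the oxazaborolidine with the quaternary C1 side as the large group and borane delivers hydride to one face, which should set (2R) under reagent control whatever the weak substrate bias.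

Step 14
Reactants: 19 (2R)-carbinol
Product: 20 C2 tert-butyldimethylsilyl ether
Conditions: t-BuMe2SiOTf, 2,6-lutidine, CH2Cl2, 0 °C
Reagents that add atoms: tert-butyldimethylsilyl trifluoromethanesulfonate, CC(C)(C)[Si](C)(C)OS(=O)(=O)C(F)(F)F
Why: Silylation of a hindered secondary alcohol with the silyl triflate; the ether survives the hydride, enolate, chromium and samarium steps that follow.

Step 15
Reactants: 20 C2 silyl ether ethyl ester
Product: 21 C9 primary alcohol
Conditions: i-Bu2AlH (2.5 equiv), CH2Cl2, −78 → 0 °C; aqueous potassium sodium tartrate
Reagents that add atoms: none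
Why: Diisobutylaluminium hydride reduction of the ester to the primary alcohol; the alkenyl iodide, silyl ether and acetonide are inert.

Step 16
Reactants: 21 C9 primary alcohol
Product: 22 C9 aldehyde
Conditions: Dess–Martin periodinane, NaHCO3, CH2Cl2, 0 °C → rt
Reagents that add atoms: none
Why: Dess–Martin oxidation under buffered conditions gives the aldehyde without epimerizing the adjacent C10 stereocentre.

Step 17
Reactants: 22 C9 aldehyde; 23 ethyl 1,3-dithiane-2-carboxylate
Product: 25 C9 carbinol β-hydroxy ester (C8 as 1,3-dithiane and C7 as ethyl ester), via lithium enolate 24 (not isolated)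
Conditions: 23, LiN(i-Pr)2, THF, −78 °C; then 22 premixed with MgBr2·OEt2, −78 °C; AcOH quench at −78 °C
Reagents that add atoms: none
Why: Aldol addition of a glyoxylate anion equivalent brings in C8 as a masked ketone and C7 as an ester. With the aldehyde oxygen chelated to the C11 acetonide oxygen (or in the Felkin–Anh arrangement with C1 as the large group) the nucleophile enters anti to the quaternary C1, which should give the target configuration at C9.

Step 18
Reactants: 25 C9 carbinol β-hydroxy ester
Product: 26 C7 aldehyde (2-formyl-1,3-dithiane) bearing the free C9 hydroxyl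
Conditions: i-Bu2AlH (2.2 equiv), CH2Cl2, −78 °C; MeOH, aqueous potassium sodium tartrate
Reagents that add atoms: none
Why: Partial reduction of an ester with diisobutylaluminium hydride at −78 °C; the aluminium hemiacetal on the quaternary dithiane carbon, held by the C9 alkoxide, should not collapse before work-up, so the aldehyde is obtained.

Step 19
Reactants: 26 C7 aldehyde
Product: 28 ring A/ring B bicycle with the C7 allylic alcohol (both C7 epimers), via alkenylchromium dichloride 27 (not isolated)
Conditions: CrCl2 (10 equiv), NiCl2 (1 mol %), DMSO/THF, rt, 2 mM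
Reagents that add atoms: none
Why: Nozaki–Hiyama–Kishi reaction: nickel-catalysed formation of the alkenylchromium species from the (Z)-iodide and its chemoselective 1,2-addition to the aldehyde form C6–C7 and close ring B as a ten-membered ring with retention of the alkene geometry. Free hydroxyl, silyl ether, acetal and dithiane groups are tolerated, and the configuration at C7 is not relied on.

Step 20
Reactants: 28 ring B allylic alcohol
Product: 29 ring B (Z)-enone (C7 ketone)
Conditions: MnO2, CH2Cl2, rt
Reagents that add atoms: none
Why: Manganese dioxide oxidizes only the allylic C7 alcohol and leaves the C9 hydroxyl; the enone geometry is held by the ring.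

Step 21
Reactants: 29 ring B enone
Product: 31 7,9-syn diol, via C9 diethylborinate 30 (not isolated)
Conditions: Et2BOMe, THF/MeOH (4:1), −78 °C; then NaBH4; AcOH, MeOH azeotrope
Reagents that add atoms: none
Why: Narasaka–Prasad reduction: the C9 hydroxyl and the C7 ketone are tied together through boron and external hydride adds axially to the half-chair chelate (1,2-reduction of the enone). This should give the 7,9-syn diol and so the target configuration at C7.

Step 22
Reactants: 31 7,9-syn diol; 32 2-bromopropanoyl bromide
Product: 33 C7 2-bromopropanoate (epimers at the bromine-bearing carbon)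
Conditions: pyridine, CH2Cl2, −40 °C
Reagents that add atoms: none
Why: Selective O-acylation: the allylic C7 hydroxyl, flanked by an sp2 carbon, should react in preference to the C9 hydroxyl, which lies between the dithiane carbon and the ring-fusion carbon C10. The mixture at the bromine-bearing carbon is of no consequence because that carbon becomes an enolate.

Step 23
Reactants: 33 C7 2-bromopropanoate
Product: 34 C9 triethylsilyl ether
Conditions: Et3SiOTf, 2,6-lutidine, CH2Cl2, −78 °C
Reagents that add atoms: triethylsilyl trifluoromethanesulfonate, CC[Si](CC)(CC)OS(=O)(=O)C(F)(F)F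
Why: Silylation of the remaining hydroxyl, so that neither acyl migration from O7 nor α-ketol chemistry can occur once the C8 ketone is unmasked.

Step 24
Reactants: 34 C9 triethylsilyl ether
Product: 35 C8 ketone
Conditions: MeI, CaCO3, MeCN/H2O (4:1), 45 °C
Reagents that add atoms: water, O
Why: Alkylative hydrolysis of the dithiane (S-methylation, ring opening, hydrolysis) under buffered conditions releases the ketone without strong acid or heavy-metal salts that would endanger the silyl ethers, the acetonide and the alkenes.

Step 25
Reactants: 35 C8 ketone
Product: 37 protected tricyclic lactone, via samarium enolate 36 (not isolated)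
Conditions: SmI2 (2.2 equiv), THF, −78 °C
Reagents that add atoms: none
Why: Intramolecular samarium Reformatsky reaction: SmI2 reduces the C–Br bond to the samarium enolate, which adds to the neighbouring C8 ketone through a five-membered chelated transition state and forms C8–C17 and the γ-lactone. The tether from O7 delivers C17, the ring torsion places C9 anti to C6 (trans fusion, hence the C8 configuration), and the C17 methyl turns away from the C9 branch towards the new hydroxyl.

Step 26
Reactants: 37 protected tricyclic lactone
Product: 38 triol acetonide (free hydroxyls at C2, C8, C9)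
Conditions: HF·pyridine, pyridine, THF, 0 °C → rt
Reagents that add atoms: none
Why: Cleavage of both silyl ethers with buffered hydrogen fluoride, which spares the acetonide and avoids basic fluoride that could reopen the β-hydroxy lactone by retro-aldol reaction.

Step 27
Reactants: 38 triol acetonide
Product: 39 diacetate acetonide
Conditions: Ac2O, pyridine, 4-dimethylaminopyridine (cat.), CH2Cl2, rt
Reagents that add atoms: acetic anhydride, CC(=O)OC(C)=O
Why: Acetylation of the two secondary hydroxyls at C2 and C9; the tertiary C8 hydroxyl does not react under these conditions and the C11 and C12 oxygens are blocked as the acetonide.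

Step 28
Reactants: 39 diacetate acetonide
Product: 40 CNP0146024.1
Conditions: AcOH/H2O (4:1), 40 °C
Reagents that add atoms: none
Why: Hydrolysis of the acetonide in aqueous acetic acid, mild enough to keep the acetates, the β-hydroxy lactone and the allylic C12 alcohol, releases the target.

## Compound list

1 | pent-1-en-3-one | C=CC(=O)CC | starting material
2 | (Z)-3-(triethylsilyloxy)penta-1,3-diene | C=C/C(O[Si](CC)(CC)CC)=C/C | intermediate
3 | ethyl (E)-3-methyl-4-oxobut-2-enoate | CCOC(=O)/C=C(C)/C=O | starting material
4 | ring A silyl enol ether: ethyl 6-formyl-2,6-dimethyl-3-(triethylsilyloxy)cyclohex-3-ene-1-carboxylate; formyl (C2, on C1) trans to ester (C9, on C10), C11 methyl cis to formyl | O=C[C@@]1(C)CC=C(O[Si](CC)(CC)CC)[C@@H](C)[C@@H]1C(=O)OCC | intermediate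
5 | ring A enone: ethyl 2-formyl-2,6-dimethyl-5-oxocyclohex-3-ene-1-carboxylate, formyl trans to ester | O=C[C@@]1(C)C=CC(=O)[C@@H](C)[C@@H]1C(=O)OCC | intermediate
6 | potassium dienolate of 5 | O=C[C@@]1(C)C=CC(O[K])=C(C)[C@@H]1C(=O)OCC | intermediate (not isolated)
7 | ring A dienyl triflate: ethyl 2-formyl-2,6-dimethyl-5-(trifluoromethylsulfonyloxy)cyclohexa-3,5-diene-1-carboxylate | O=C[C@@]1(C)C=CC(OS(=O)(=O)C(F)(F)F)=C(C)[C@@H]1C(=O)OCC | intermediate
8 | ring A diene aldehyde: ethyl 2-formyl-2,6-dimethylcyclohexa-3,5-diene-1-carboxylate | O=C[C@@]1(C)C=CC=C(C)[C@@H]1C(=O)OCC | intermediate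
9 | ring A diene carbinol: ethyl 2-(1-hydroxyethyl)-2,6-dimethylcyclohexa-3,5-diene-1-carboxylate, both C2 epimers | CC(O)[C@@]1(C)C=CC=C(C)[C@@H]1C(=O)OCC | intermediate
10 | ring A diene methyl ketone: ethyl 2-acetyl-2,6-dimethylcyclohexa-3,5-diene-1-carboxylate | CC(=O)[C@@]1(C)C=CC=C(C)[C@@H]1C(=O)OCC | intermediate
11 | ring A cis-diol: ethyl 2-acetyl-5,6-dihydroxy-2,6-dimethylcyclohex-3-ene-1-carboxylate; C11 and C12 hydroxyls cis, syn to H-10 and the acetyl group, trans to the ester | CC(=O)[C@@]1(C)C=C[C@@H](O)[C@@](C)(O)[C@@H]1C(=O)OCC | intermediate
12 | ring A acetonide methyl ketone: 11,12-O-isopropylidene derivative of 11 | CC(=O)[C@@]1(C)C=C[C@H]2OC(C)(C)O[C@@]2(C)[C@@H]1C(=O)OCC | intermediate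
13 | prop-2-yn-1-ol | C#CCO | starting material
14 | bromomagnesium (Z)-3-(bromomagnesio)-2-methylprop-2-en-1-olate | Br[Mg]OC/C(C)=C\[Mg]Br | intermediate (not isolated)
15 | (Z)-3-iodo-2-methylprop-2-en-1-ol | OC/C(C)=C\I | intermediate
16 | (Z)-3-bromo-1-iodo-2-methylprop-1-ene | BrC/C(C)=C\I | intermediate
17 | lithium enolate of 12 (enolate carbon C3) | [Li]OC(=C)[C@@]1(C)C=C[C@H]2OC(C)(C)O[C@@]2(C)[C@@H]1C(=O)OCC | intermediate (not isolated)
18 | C2 ketone: acetonide-protected ring A ethyl ester with the (Z)-5-iodo-4-methylpent-4-enoyl group (C2–C6) on C1 | I\C=C(C)/CCC(=O)[C@@]1(C)C=C[C@H]2OC(C)(C)O[C@@]2(C)[C@@H]1C(=O)OCC | intermediate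
19 | (2R)-carbinol of 18 | I\C=C(C)/CC[C@@H](O)[C@@]1(C)C=C[C@H]2OC(C)(C)O[C@@]2(C)[C@@H]1C(=O)OCC | intermediate
20 | C2 tert-butyldimethylsilyl ether of 19 | I\C=C(C)/CC[C@@H](O[Si](C)(C)C(C)(C)C)[C@@]1(C)C=C[C@H]2OC(C)(C)O[C@@]2(C)[C@@H]1C(=O)OCC | intermediate
21 | C9 primary alcohol (hydroxymethyl on C10) | I\C=C(C)/CC[C@@H](O[Si](C)(C)C(C)(C)C)[C@@]1(C)C=C[C@H]2OC(C)(C)O[C@@]2(C)[C@@H]1CO | intermediate
22 | C9 aldehyde (formyl on C10) | I\C=C(C)/CC[C@@H](O[Si](C)(C)C(C)(C)C)[C@@]1(C)C=C[C@H]2OC(C)(C)O[C@@]2(C)[C@@H]1C=O | intermediate
23 | ethyl 1,3-dithiane-2-carboxylate | CCOC(=O)C1SCCCS1 | starting material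
24 | lithium enolate of 23 | CCOC(O[Li])=C1SCCCS1 | intermediate (not isolated)
25 | C9 carbinol β-hydroxy ester: C9 hydroxyl as in the target, C8 as 1,3-dithiane, C7 as ethyl ester | I\C=C(C)/CC[C@@H](O[Si](C)(C)C(C)(C)C)[C@@]1(C)C=C[C@H]2OC(C)(C)O[C@@]2(C)[C@@H]1[C@@H](O)C1(C(=O)OCC)SCCCS1 | intermediate
26 | C7 aldehyde: 2-formyl-1,3-dithiane at C8, free C9 hydroxyl, (Z)-alkenyl iodide at C6 | I\C=C(C)/CC[C@@H](O[Si](C)(C)C(C)(C)C)[C@@]1(C)C=C[C@H]2OC(C)(C)O[C@@]2(C)[C@@H]1[C@@H](O)C1(C=O)SCCCS1 | intermediate
27 | alkenylchromium dichloride from 26 (chromium on C6) | Cl[Cr](Cl)\C=C(C)/CC[C@@H](O[Si](C)(C)C(C)(C)C)[C@@]1(C)C=C[C@H]2OC(C)(C)O[C@@]2(C)[C@@H]1[C@@H](O)C1(C=O)SCCCS1 | intermediate (not isolated)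
28 | ring A/ring B bicycle: (5Z)-alkene, C7 allylic alcohol (both epimers), C8 dithiane, C9 hydroxyl, C2 silyl ether, C11/C12 acetonide | O[C@@H]1[C@H]2[C@]3(C)OC(C)(C)O[C@@H]3C=C[C@]2(C)[C@H](O[Si](C)(C)C(C)(C)C)CC/C(C)=C\C(O)C12SCCCS2 | intermediate
29 | ring B (Z)-enone: C7 ketone of 28 | O[C@@H]1[C@H]2[C@]3(C)OC(C)(C)O[C@@H]3C=C[C@]2(C)[C@H](O[Si](C)(C)C(C)(C)C)CC/C(C)=C\C(=O)C12SCCCS2 | intermediate
30 | C9 diethylborinate of 29 | CCB(CC)O[C@@H]1[C@H]2[C@]3(C)OC(C)(C)O[C@@H]3C=C[C@]2(C)[C@H](O[Si](C)(C)C(C)(C)C)CC/C(C)=C\C(=O)C12SCCCS2 | intermediate (not isolated)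
31 | 7,9-syn diol: C7 and C9 hydroxyls as in the target | O[C@@H]1[C@H]2[C@]3(C)OC(C)(C)O[C@@H]3C=C[C@]2(C)[C@H](O[Si](C)(C)C(C)(C)C)CC/C(C)=C\[C@H](O)C12SCCCS2 | intermediate
32 | 2-bromopropanoyl bromide (racemic) | CC(Br)C(Br)=O | starting material
33 | C7 2-bromopropanoate of 31 (epimers at the bromine-bearing carbon) | O[C@@H]1[C@H]2[C@]3(C)OC(C)(C)O[C@@H]3C=C[C@]2(C)[C@H](O[Si](C)(C)C(C)(C)C)CC/C(C)=C\[C@H](OC(=O)C(C)Br)C12SCCCS2 | intermediate
34 | C9 triethylsilyl ether of 33 | CC[Si](CC)(CC)O[C@@H]1[C@H]2[C@]3(C)OC(C)(C)O[C@@H]3C=C[C@]2(C)[C@H](O[Si](C)(C)C(C)(C)C)CC/C(C)=C\[C@H](OC(=O)C(C)Br)C12SCCCS2 | intermediate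
35 | C8 ketone: ring B α-(2-bromopropanoyloxy) ketone | CC[Si](CC)(CC)O[C@@H]1[C@H]2[C@]3(C)OC(C)(C)O[C@@H]3C=C[C@]2(C)[C@H](O[Si](C)(C)C(C)(C)C)CC/C(C)=C\[C@H](OC(=O)C(C)Br)C1=O | intermediate
36 | samarium enolate of the C7 propanoate of 35 | CC[Si](CC)(CC)O[C@@H]1[C@H]2[C@]3(C)OC(C)(C)O[C@@H]3C=C[C@]2(C)[C@H](O[Si](C)(C)C(C)(C)C)CC/C(C)=C\[C@H](OC(O[Sm](I)I)=CC)C1=O | intermediate (not isolated)
37 | protected tricyclic lactone: C8 hydroxyl and C17 methyl as in the target, C9 triethylsilyl ether, C2 tert-butyldimethylsilyl ether, C11/C12 acetonide | CC[Si](CC)(CC)O[C@@H]1[C@H]2[C@]3(C)OC(C)(C)O[C@@H]3C=C[C@]2(C)[C@H](O[Si](C)(C)C(C)(C)C)CC/C(C)=C\[C@@H]2OC(=O)[C@H](C)[C@]21O | intermediate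
38 | triol acetonide: free hydroxyls at C2, C8, C9 | O[C@@H]1[C@H]2[C@]3(C)OC(C)(C)O[C@@H]3C=C[C@]2(C)[C@H](O)CC/C(C)=C\[C@@H]2OC(=O)[C@H](C)[C@]21O | intermediate
39 | diacetate acetonide: C2 and C9 acetates | CC(=O)O[C@@H]1[C@H]2[C@]3(C)OC(C)(C)O[C@@H]3C=C[C@]2(C)[C@H](OC(C)=O)CC/C(C)=C\[C@@H]2OC(=O)[C@H](C)[C@]21O | intermediate
40 | CNP0146024.1 | CC(=O)O[C@@H]1[C@H]2[C@](C)(O)[C@H](O)C=C[C@]2(C)[C@H](OC(C)=O)CC/C(C)=C\[C@@H]2OC(=O)[C@H](C)[C@]21O | target

## Step count and uncertain steps

Total: 28 steps. Longest linear sequence: 26 steps (steps 1–9 and 12–28, from 1). Steps 10 and 11 form the side branch to 16.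

**Step 2 (key step).** The ester-bearing dienophile may react with lower enantio- or regioselectivity than simpler enals. Mukaiyama–Michael addition may compete with cycloaddition, and the strong acid activator may desilylate the enol ether. The fallback sets out from 2 and 3, which are combined under an achiral Lewis acid (Me2AlCl, CH2Cl2, −78 °C) to give 4 as the racemate. The racemic series is carried through steps 3 to 12 unchanged, and the reagent-controlled reduction of step 13 serves as the resolving step. The mirror-image ketone gives the diastereomeric (2R)-carbinol F1, which is removed by chromatography, and the route is rejoined at 19.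

**Step 4.** The amide base may add to the formyl group, the dienolate may undergo aldol reaction with the aldehyde of a second molecule, or the vinylogous β-dicarbonyl system may lose its formyl group. The fallback sets out from 5. The aldehyde is masked as the dimethyl acetal F2 (HC(OMe)3, MeOH, pyridinium p-toluenesulfonate). This is taken as in steps 4 and 5 to the dienyl triflate acetal F3 and the diene acetal F4. Oxalic acid on wet silica frees the aldehyde, and the route is rejoined at 8.

**Step 17.** Facial selectivity at C9 may be poor, because both α-branches (C1 and C11) are fully substituted, and the adduct may revert by retro-aldol cleavage on warming. The fallback sets out from 22. If the addition gives mainly the C9 epimer F5, this is oxidized with Dess–Martin periodinane to the C9 ketone F6 and reduced with NaBH4/CeCl3. Hydride then takes the path the carbon nucleophile took, which places the hydroxyl on the other side, and the route is rejoined at 25.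

**Step 19.** Ten-membered ring closure may be slower than intermolecular coupling or protodemetalation of the alkenylchromium species, and the dithiane sulfur may inhibit the nickel co-catalyst. The fallback closes ring B at C5=C6 by metathesis and sets out from 26. Vinylmagnesium bromide adds to the aldehyde to give the C7 vinyl carbinol F7. The C6 iodide is removed with Bu3SnH and Pd(PPh3)4 (zerovalent palladium) to give the 1,1-disubstituted alkene F8. Ring-closing metathesis with the second-generation Grubbs catalyst RuCl2(=CHPh)(H2IMes)(PCy3) should close the ring as the ring-cis (Z) alkene, and the route is rejoined at 28.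

**Step 25.** SmI2 may cleave the C7–O bond α to the ketone in competition with enolate formation, the lactone may reopen by retro-aldol reaction, or C17 may form with the wrong configuration.

## Further compounds

F1 | step 2 | (2R)-carbinol on the mirror-image ring A (diastereomer of 19 from the enantiomeric ketone) | I\C=C(C)/CC[C@@H](O)[C@]1(C)C=C[C@@H]2OC(C)(C)O[C@]2(C)[C@H]1C(=O)OCC
F2 | step 4 | dimethyl acetal of enone 5 | COC(OC)[C@@]1(C)C=CC(=O)[C@@H](C)[C@@H]1C(=O)OCC
F3 | step 4 | dimethyl acetal of dienyl triflate 7 | COC(OC)[C@@]1(C)C=CC(OS(=O)(=O)C(F)(F)F)=C(C)[C@@H]1C(=O)OCC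
F4 | step 4 | dimethyl acetal of diene aldehyde 8 | COC(OC)[C@@]1(C)C=CC=C(C)[C@@H]1C(=O)OCC
F5 | step 17 | C9 epimer of 25 | I\C=C(C)/CC[C@@H](O[Si](C)(C)C(C)(C)C)[C@@]1(C)C=C[C@H]2OC(C)(C)O[C@@]2(C)[C@@H]1[C@H](O)C1(C(=O)OCC)SCCCS1
F6 | step 17 | C9 ketone (β-keto ester) from 25 or F5 | I\C=C(C)/CC[C@@H](O[Si](C)(C)C(C)(C)C)[C@@]1(C)C=C[C@H]2OC(C)(C)O[C@@]2(C)[C@@H]1C(=O)C1(C(=O)OCC)SCCCS1
F7 | step 19 | C7 vinyl carbinol from 26 (C7 epimers) | I\C=C(C)/CC[C@@H](O[Si](C)(C)C(C)(C)C)[C@@]1(C)C=C[C@H]2OC(C)(C)O[C@@]2(C)[C@@H]1[C@@H](O)C1(C(O)C=C)SCCCS1
F8 | step 19 | deiodinated diene for ring-closing metathesis (C7 epimers) | C=C(C)CC[C@@H](O[Si](C)(C)C(C)(C)C)[C@@]1(C)C=C[C@H]2OC(C)(C)O[C@@]2(C)[C@@H]1[C@@H](O)C1(C(O)C=C)SCCCS1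
A1 | alternative 1 | thirteen-membered C7-tributylstannyl allylic ether | CC(C)(C)[Si](C)(C)O[C@@H]1[C@H]2[C@](C)(O3)[C@H](OC3(C)C)C=C[C@]2(C)[C@H](O[Si](C)(C)C(C)(C)C)CC/C(C)=C\C([Sn](CCCC)(CCCC)CCCC)OCC(C)=C1
A2 | alternative 1 | ring A/ring B carbinol with C7 hydroxyl and C8 isopropenyl group | CC(C)(C)[Si](C)(C)O[C@@H]1[C@H]2[C@](C)(O3)[C@H](OC3(C)C)C=C[C@]2(C)[C@H](O[Si](C)(C)C(C)(C)C)CC/C(C)=C\[C@H](O)[C@H]1C(C)=C
A3 | alternative 2 | 5-(tert-butyldimethylsilyloxy)-2-methylcyclohex-2-enone | CC1=CC[C@H](O[Si](C)(C)C(C)(C)C)CC1=O
A4 | alternative 2 | (Z)-6-(4-methoxybenzyloxy)-4-methylhex-4-enal | O=CCC/C(C)=C\COCc1ccc(OC)cc1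
A5 | alternative 2 | ring A ketone with C9 silylmethyl, quaternary C1 and C2 carbinol | CC(C)O[Si](C)(C)C[C@H]1C[C@H](O[Si](C)(C)C(C)(C)C)CC(=O)[C@]1(C)[C@H](O)CC/C(C)=C\COCc1ccc(OC)cc1
A6 | alternative 3 | fourteen-membered macrocycle with C13 enone, C12 tert-butyl carbonate and butenolide | CC(C)(C)[Si](C)(C)O[C@@H]1/C=C(C)/[C@H](OC(=O)OC(C)(C)C)C(=O)/C=C(C)/[C@H](O[Si](C)(C)C(C)(C)C)CC/C(C)=C\[C@@H]2OC(=O)C(C)=C21
A7 | alternative 3 | trans-fused ring A/ring B core with C11/C12 cyclic carbonate, C13 ketone and butenolide | CC(C)(C)[Si](C)(C)O[C@@H]1[C@H]2[C@](C)(O3)[C@H](OC3=O)C(=O)C[C@]2(C)[C@H](O[Si](C)(C)C(C)(C)C)CC/C(C)=C\[C@@H]2OC(=O)C(C)=C21
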